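## The problem

The target (26) is a bis-chromone: C5 of chromone A (2-isopropyl-8-methoxy) is joined through one methylene carbon to C2' of chromone B (7'-hydroxy-5'-(2-oxopropyl); primed locants). It has no stereocentre, so the task is one of connectivity and substitution pattern. The only stereocentre of the route, C8a' of the cycloadduct 23, is transient and controls nothing.

The benzene ring of chromone B is a 1,2,3,5-tetrasubstituted resorcinol: carbon substituents on the neighbours C4a' and C5', oxygens on C7' and C8a'. Substitution on a preformed arene does not give this pattern cleanly.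

The two oxygens outside the rings must stay distinguishable. The 8-methoxy group has to survive whatever frees the 7'-hydroxyl, so a late demethylation is excluded.

Several groups are fragile:
- Both 4-pyranone rings are opened by hydroxide and amines.
- The bridging methylene is benzylic and vinylogously α to C4'=O, hence acidic and oxidisable.
- The 2-oxopropyl ketone is enolisable and sits peri to C4'=O; it is carried as a dioxolane to the last step.

The feature that opens the key step is that C4a'=C8a' of chromone B is also the C5=C6 bond of a 4-pyranone. In kojic acid (8) C8a' is an unsubstituted β-carbon of a vinylogous ester, C4a' carries a hydroxyl and C2' carries the future bridge carbon. The carbons C5'–C8' can therefore be added as a 1,1-disubstituted alkene on C4a' (C5', C6') and an oxygen-bearing alkyne (C7', C8').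

The price is a dihydroarene whose sp3 carbon C8a' carries the pyranone oxygen. Loss of that oxygen is a second way to aromatise, so dehydrogenation has to outrun elimination.

## Retrosynthesis

**26 to 24 (via 25).** Only the O7'–Si bond and the dioxolane are cut. O7' is masked as a triisopropylsilyl ether because silicon arrives with the alkyne and fluoride leaves the 8-methoxy group alone. The ketone stays a ketal so that no enolisable carbonyl is present during the couplings and the cycloaddition. The forward step asks only for buffered fluoride, then dilute acid.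

**24 to 23.** Two hydrogens are added back, at C6' and C8a'. The dihydroarene 23 is what an alkyne gives with a diene. The forward dehydrogenation must be fast and neutral, because 23 can also aromatise by expelling O1' from C8a'.

**23 to 18 and 22.** The bonds C8'–C8a' and C6'–C7' are cut, a [4+2] disconnection of the benzene ring of chromone B.
- The neighbouring cut through the pyranone C–O bonds (classical chromone closure) needs a fully substituted ring-B acetophenone that is no easier than the target half.
- The reverse orientation of the two-carbon unit would place oxygen on C8'.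
- This cut removes the arene and its four substituents and leaves 18, a 2,5-disubstituted 4-pyranone, and siloxyalkyne 22.
- The forward reaction must bond the nucleophilic alkyne carbon to C8a' only, close the six-membered ring and not a cyclobutene, and leave the adduct intact.

**22 to 19.** The O–Si and C–O bonds are cut. Acetylene 19 is oxidised as its monolithium salt to the ynolate and silylated on oxygen. The bulky silyl group is needed for O-silylation and for a storable ynol ether.

**18 to 13 and 17.** The C4a'–C5' bond is cut, a Stille coupling of pyranone triflate 13 with the 2-stannyl-1-alkene 17. The cut sits where kojic acid has its enolic hydroxyl. The alternative (an acylpyranone followed by methylenation) is longer. The forward coupling has to cope with a 1-substituted vinylstannane and needs copper assistance.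

**17 to 16 to 14.** Stannane 17 comes from alkyne 16 by stannylmetalation with tin on the internal carbon. Alkyne 16 comes from ester 14 by one-carbon homologation. Ester 14 is the ethylene ketal of ethyl acetoacetate and already holds the protected 2-oxopropyl chain.

**13 to 12 to 11 to 7 and 10.** The triflate comes from enol 12, and the enol from its 4-methoxybenzyl ether 11. In 11 the bond between C5 of chromone A and the bridge carbon is cut.
- Cutting on the other side of the bridge would need a C2'-metallated or C2'-halogenated pyranone, which kojic acid does not offer; its hydroxymethyl carbon is the bridge.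
- The forward sp2–sp3 Suzuki coupling joins boronate 7 and chloride 10.
- The enol must be masked during it. A free enol chelates palladium, and a triflate would compete with the chloride in oxidative addition.

**10 to 9 to 8.** Chloride 10 comes from alcohol 9, the 4-methoxybenzyl ether of kojic acid 8; two functional-group steps.

**7 to 6 to 4 to 2 to 1.** The C–B bond is cut back to bromide 6. The pyranone of chromone A is opened at O1–C2 and C2–C3 to methyl ketone 4 and an isobutyrate ester. The acetyl group of 4 is removed from the carbon flanked by oxygen and bromine in 2, where directed lithiation places it. Ether 2 is the methoxymethyl ether of 5-bromo-2-methoxyphenol 1, which already has the methoxy group and the bromine in the right places.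

## Roads not taken

**Alternative 1:** The cut is the C4a'–C5' bond of the benzene ring of chromone B, made first and alone.
- **Forward key step:** the diketo-dioxinone A2 is treated with triethylamine; the dioxinone carbon beside the lactone carbonyl attacks the distal ketone, and dehydration gives the resorcylate A1.
- **Merits:** the polyketide folding itself places the oxygens at C7' and C8a', the carboxyl carbon C4' and the ketal chain at C5'. Conditions are mild and the reaction type is established. A1 is an activated salicylate that can acylate a ketone enolate towards the 1,3-diketone of pyranone B.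
- **Weak points:** A2 needs successive C-acylations of dioxinone dienolates. Its ketal carbon is β to a ketone and can be lost by elimination under base. The chain has more than one aldol mode. After A1, pyranone B must still be closed and chromone A attached through an enolisable arylacetone, with O7' protected.
- **Comparison:** every step has precedent, which the chosen plan cannot claim for step 14. It is at least as long and linear in its second half. The chosen plan sets against it convergence and the fact that bridge carbon and pyranone B come ready-made in 8.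

**Alternative 2:** The cut is the C6–C7 bond of the benzene ring of chromone A.
- **Forward key step:** the dialkenyl pyranone A4 undergoes thermal disrotatory 6π-electrocyclisation to the dihydrochromone A3, to be dehydrogenated later.
- **Merits:** no reagent is needed and hexatriene closures of this kind are better precedented than step 14. The positions of the 8-methoxy group and the C5 side chain are fixed by which alkenyl group sits where. A3 has no leaving group on an sp3 ring-fusion carbon, so it lacks the ring-opening hazard of 23; in this respect it is the safer key step.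
- **Weak points:** it spends the key step on the easy ring, which steps 1–3 give in three classical operations from 1. A4 needs two different alkenyl groups on neighbouring pyranone carbons, one an acid-labile 1-methoxyvinyl ether. The acetate arm of A3 still needs a ring-B acetophenone with the ketal chain for chromone B.
- **Comparison:** safer at its key step, but longer overall and it leaves the difficult resorcinol half unsolved. The chosen plan sets against it a key step that deals with the hard ring.

**Alternative 3:** The cut is the C8a'–O1' bond of chromone B.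
- **Forward key step:** the enolate of diketone A6 (K2CO3) displaces one of two equivalent ortho fluorides through oxygen and gives the fluorochromone A5.
- **Merits:** the closure is a robust, known chromone synthesis. Symmetry removes the regiochemical question and no oxidation is needed. The remaining fluoride at C5' is peri to the carbonyl and activated for a second displacement by an acetoacetate-type carbanion, which would give the 2-oxopropyl group after dealkoxycarbonylation.
- **Weak points:** that carbanion displacement on A5 competes with conjugate addition at C2' and with deprotonation of the bridging methylene. A6 needs a Claisen condensation between two enolisable partners. The benzyl ether adds a hydrogenolysis. The sequence is linear.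
- **Comparison:** step by step this is probably the more reliable road and it is of similar length. The chosen plan sets against it convergence (three fragments of at most four steps, joined by two cross-couplings), a ring-B pattern fixed by the connectivity of one cycloaddition, and a side chain installed as a robust ketal before the arene exists. If step 14 fails, the fallback below uses this classical logic.

Key step: step 14

Assumption: ethyl (2-methyl-1,3-dioxolan-2-yl)acetate 14 (the ethylene ketal of ethyl acetoacetate, sold as a fragrance chemical) and acetylene 19 are taken as purchased; primed locants refer to chromone B.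

## Route

Step 1
Reactants: 1 5-bromo-2-methoxyphenol
Product: 2 4-bromo-1-methoxy-2-(methoxymethoxy)benzene
Conditions: MOMCl, iPr2NEt, CH2Cl2, 0 °C to rt
Reagents that add atoms: chloromethyl methyl ether, COCCl
Why: O-Alkylation of the phenol by the α-chloro ether (methoxymethyl protection); the acetal oxygen later directs lithiation and the group is lost in the acid of step 3.

Step 2
Reactants: 2 4-bromo-1-methoxy-2-(methoxymethoxy)benzene
Product: 4 1-[6-bromo-3-methoxy-2-(methoxymethoxy)phenyl]ethan-1-one, via aryllithium 3 (not isolated)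
Conditions: LiN(iPr)2, THF, −78 °C; N-methoxy-N-methylacetamide, −78 to −40 °C; H2O quench
Reagents that add atoms: N-methoxy-N-methylacetamide, CC(=O)N(C)OC
Why: Directed ortho-metalation: the proton flanked by the acetal oxygen and bromine is the most acidic, and lithium diisopropylamide at −78 °C should remove it without bromine–lithium exchange or aryne formation. The aryllithium is acylated by the Weinreb amide, whose chelated tetrahedral adduct prevents a second addition.

Step 3
Reactants: 4 1-[6-bromo-3-methoxy-2-(methoxymethoxy)phenyl]ethan-1-one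
Product: 6 5-bromo-8-methoxy-2-(propan-2-yl)-4H-chromen-4-one, via diketone 5 (not isolated)
Conditions: NaH, ethyl 2-methylpropanoate, THF, reflux; then conc. HCl, MeOH, 60 °C
Reagents that add atoms: ethyl 2-methylpropanoate, CCOC(=O)C(C)C
Why: Claisen condensation of the methyl ketone enolate with the ester gives the 1,3-diketone. Acid then cleaves the acetal, and the freed phenol cyclodehydrates onto the isobutyryl carbonyl (standard chromone synthesis).

Step 4
Reactants: 6 5-bromo-8-methoxy-2-(propan-2-yl)-4H-chromen-4-one
Product: 7 8-methoxy-2-(propan-2-yl)-5-(4,4,5,5-tetramethyl-1,3,2-dioxaborolan-2-yl)-4H-chromen-4-one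
Conditions: B2pin2, Pd(dppf)Cl2 (5 mol %), KOAc, 1,4-dioxane, 90 °C
Reagents that add atoms: bis(pinacolato)diboron, CC1(C)OB(OC1(C)C)B1OC(C)(C)C(C)(C)O1
Why: Miyaura borylation; oxidative addition of zerovalent palladium into the electron-poor aryl bromide is easy, and acetate is too weak a base to open the pyranone.

Step 5
Reactants: 8 kojic acid (5-hydroxy-2-(hydroxymethyl)-4H-pyran-4-one)
Product: 9 2-(hydroxymethyl)-5-[(4-methoxyphenyl)methoxy]-4H-pyran-4-one
Conditions: 4-methoxybenzyl chloride, K2CO3, DMF, 70 °C
Reagents that add atoms: 4-methoxybenzyl chloride, COc1ccc(CCl)cc1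
Why: Williamson etherification; the enolic 5-hydroxyl is about as acidic as a phenol and is alkylated selectively over the primary alcohol under carbonate conditions.

Step 6
Reactants: 9 2-(hydroxymethyl)-5-[(4-methoxyphenyl)methoxy]-4H-pyran-4-one
Product: 10 2-(chloromethyl)-5-[(4-methoxyphenyl)methoxy]-4H-pyran-4-one
Conditions: PPh3, N-chlorosuccinimide, THF, 0 °C to rt
Reagents that add atoms: N-chlorosuccinimide, O=C1CCC(=O)N1Cl
Why: Appel-type chlorination under neutral conditions, so the acid-labile 4-methoxybenzyl ether survives; the hydroxymethyl carbon reacts like a benzylic one.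

Step 7
Reactants: 7 8-methoxy-2-(propan-2-yl)-5-(4,4,5,5-tetramethyl-1,3,2-dioxaborolan-2-yl)-4H-chromen-4-one; 10 2-(chloromethyl)-5-[(4-methoxyphenyl)methoxy]-4H-pyran-4-one
Product: 11 8-methoxy-5-({5-[(4-methoxyphenyl)methoxy]-4-oxo-4H-pyran-2-yl}methyl)-2-(propan-2-yl)-4H-chromen-4-one
Conditions: Pd(OAc)2 (5 mol %), SPhos (10 mol %), K3PO4, toluene/H2O 10:1, 80 °C
Reagents that add atoms: none
Why: Suzuki–Miyaura coupling of an sp3 electrophile: the pyranylmethyl chloride undergoes oxidative addition like a benzyl chloride and has no β-hydrogen. The bulky biaryl phosphine helps transmetalation of the ortho-substituted boronate.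

Step 8
Reactants: 11 8-methoxy-5-({5-[(4-methoxyphenyl)methoxy]-4-oxo-4H-pyran-2-yl}methyl)-2-(propan-2-yl)-4H-chromen-4-one
Product: 12 5-[(5-hydroxy-4-oxo-4H-pyran-2-yl)methyl]-8-methoxy-2-(propan-2-yl)-4H-chromen-4-one
Conditions: CF3CO2H, anisole, CH2Cl2, 0 °C to rt
Reagents that add atoms: none
Why: Acidolysis of the 4-methoxybenzyl ether; anisole traps the benzyl cation so that it does not alkylate the pyranone or the bridge, and the aryl methyl ether is untouched.

Step 9
Reactants: 12 5-[(5-hydroxy-4-oxo-4H-pyran-2-yl)methyl]-8-methoxy-2-(propan-2-yl)-4H-chromen-4-one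
Product: 13 6-{[8-methoxy-4-oxo-2-(propan-2-yl)-4H-chromen-5-yl]methyl}-4-oxo-4H-pyran-3-yl trifluoromethanesulfonate
Conditions: PhNTf2, Et3N, DMAP (cat.), CH2Cl2, 0 °C to rt
Reagents that add atoms: N-phenylbis(trifluoromethanesulfonimide), O=S(=O)(N(c1ccccc1)S(=O)(=O)C(F)(F)F)C(F)(F)F
Why: O-Sulfonylation of the enol with a mild triflating agent; triflates of 3-hydroxy-4-pyranones are established partners for palladium couplings.

Step 10
Reactants: 14 ethyl (2-methyl-1,3-dioxolan-2-yl)acetate
Product: 16 2-methyl-2-(prop-2-yn-1-yl)-1,3-dioxolane, via aldehyde 15 (not isolated)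
Conditions: iBu2AlH, CH2Cl2, −78 °C; then MeOH, K2CO3, dimethyl (1-diazo-2-oxopropyl)phosphonate, −78 °C to rt
Reagents that add atoms: dimethyl (1-diazo-2-oxopropyl)phosphonate, CC(=O)C(=[N+]=[N-])P(=O)(OC)OC
Why: Half-reduction of the ester to the aluminium hemiacetal, then Seyferth–Gilbert homologation with the Ohira–Bestmann reagent in the same flask; the mild carbonate conditions should spare the β-ketal aldehyde.

Step 11
Reactants: 16 2-methyl-2-(prop-2-yn-1-yl)-1,3-dioxolane
Product: 17 trimethyl[3-(2-methyl-1,3-dioxolan-2-yl)prop-1-en-2-yl]stannane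
Conditions: Me3SnSnMe3, MeLi, THF, −20 °C; CuBr·SMe2, −78 °C; then 16, MeOH, −78 to −60 °C
Reagents that add atoms: hexamethylditin, C[Sn](C)(C)[Sn](C)(C)C
Why: Stannylcupration of a terminal alkyne (Piers protocol): syn addition of the tin–copper reagent is reversible, and methanol protonates the adduct that has tin on the internal carbon. This gives the 2-stannyl-1-alkene needed for the branched alkenyl group.

Step 12
Reactants: 13 6-{[8-methoxy-4-oxo-2-(propan-2-yl)-4H-chromen-5-yl]methyl}-4-oxo-4H-pyran-3-yl trifluoromethanesulfonate; 17 trimethyl[3-(2-methyl-1,3-dioxolan-2-yl)prop-1-en-2-yl]stannane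
Product: 18 8-methoxy-5-({5-[3-(2-methyl-1,3-dioxolan-2-yl)prop-1-en-2-yl]-4-oxo-4H-pyran-2-yl}methyl)-2-(propan-2-yl)-4H-chromen-4-one
Conditions: Pd(PPh3)4 (10 mol %), CuCl, LiCl, DMSO, 60 °C
Reagents that add atoms: none
Why: Stille coupling; CuCl and LiCl speed the transmetalation of the hindered 1-substituted vinylstannane and suppress cine substitution. The neutral medium spares the triflate, the ketal and the acidic bridge.

Step 13
Reactants: 19 acetylene
Product: 22 (ethynyloxy)tri(propan-2-yl)silane, via lithium acetylide 20 (not isolated), via lithium ethynolate 21 (not isolated)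
Conditions: 19 (excess), nBuLi (1 equiv), THF, −78 °C; LiOOtBu (from tBuOOH, LiN(SiMe3)2), −78 to −20 °C; iPr3SiOTf, −78 to 0 °C
Reagents that add atoms: tert-butyl hydroperoxide, CC(C)(C)OO; triisopropylsilyl trifluoromethanesulfonate, CC(C)[Si](OS(=O)(=O)C(F)(F)F)(C(C)C)C(C)C
Why: Oxidation of a lithium acetylide with lithium tert-butyl peroxide gives the ynolate, and the bulky silyl triflate silylates it on oxygen, the established route to siloxyalkynes from terminal alkynes. One equivalent of base on excess acetylene at low temperature keeps the monoacetylide.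

Step 14
Reactants: 18 8-methoxy-5-({5-[3-(2-methyl-1,3-dioxolan-2-yl)prop-1-en-2-yl]-4-oxo-4H-pyran-2-yl}methyl)-2-(propan-2-yl)-4H-chromen-4-one; 22 (ethynyloxy)tri(propan-2-yl)silane
Product: 23 2-{[8-methoxy-4-oxo-2-(propan-2-yl)-4H-chromen-5-yl]methyl}-5-[(2-methyl-1,3-dioxolan-2-yl)methyl]-7-{[tri(propan-2-yl)silyl]oxy}-6,8a-dihydro-4H-chromen-4-one (racemic at C8a')
Conditions: 22 (3 equiv), AgNTf2 (10 mol %), 4 Å MS, CH2Cl2, −40 °C to rt; filtration through basic alumina, crude 23 used at once
Reagents that add atoms: none
Why: Proposed new method: the C4a'=C8a' bond of pyranone 18 and its exocyclic 1,1-disubstituted alkene form a diene whose LUMO is lowered by the cross-conjugated C4' carbonyl, so it should accept the electron-rich siloxyalkyne 22 in an inverse-demand [4+2] cycloaddition; the closest known reactions are Diels–Alder reactions of 3-vinylchromones with enamines and ynamines, AgNTf2-catalysed additions of siloxyalkynes to enones and 1,2-diazines, and benzannulations with siloxyalkynes. The unsubstituted alkyne carbon (future C8'), which is the nucleophilic terminus of the ynol ether, bonds to the electrophilic β-carbon C8a', and the silyloxy-bearing carbon (C7') bonds to the alkene terminus C6'; in the stepwise limit this is a conjugate addition giving a silyl ketenium ion and a dienolate that collapse through the γ-carbon C6'. The carbocycle therefore closes as a six-membered ring in a [4+2] mode (in the stepwise limit a 6-exo attack of C6' on the C=O+ carbon), which should be favoured over four-ring closure at C4a' because that would give a strained cyclobutene at a quaternary carbon. The one new stereocentre, C8a', has no controlling element and needs none: 23 forms as a racemate and the centre becomes sp2 in step 15. Regioselectivity (oxygen on C7', not C8') follows from the polarity of the siloxyalkyne. Site selectivity follows from C8a' being the only unsubstituted β-carbon of a vinylogous ester in 18 (C2' and C2 of chromone A are fully substituted) and the only one that can relay charge to a pendant alkene. The triisopropylsilyl group keeps the ketenium from losing silicon and gives an enol ether that survives filtration. Because 23 can aromatise by 1,4-elimination of the ring oxygen O1' from C8a', the reaction is run cold and free of base and protic acid, and the crude adduct is oxidised at once.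

Step 15
Reactants: 23 2-{[8-methoxy-4-oxo-2-(propan-2-yl)-4H-chromen-5-yl]methyl}-5-[(2-methyl-1,3-dioxolan-2-yl)methyl]-7-{[tri(propan-2-yl)silyl]oxy}-6,8a-dihydro-4H-chromen-4-one
Product: 24 2-{[8-methoxy-4-oxo-2-(propan-2-yl)-4H-chromen-5-yl]methyl}-5-[(2-methyl-1,3-dioxolan-2-yl)methyl]-7-{[tri(propan-2-yl)silyl]oxy}-4H-chromen-4-one
Conditions: DDQ (1.1 equiv), CH2Cl2, −20 to 0 °C
Reagents that add atoms: none
Why: Quinone dehydrogenation of a 1,4-cyclohexadiene: hydride is abstracted from C8a' (allylic, next to O1' and vinylogous to the silyl enol ether) or from the doubly allylic C6', and loss of the other proton gives the arene. The C8a' stereocentre disappears and the silyl ether is kept.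

Step 16
Reactants: 24 2-{[8-methoxy-4-oxo-2-(propan-2-yl)-4H-chromen-5-yl]methyl}-5-[(2-methyl-1,3-dioxolan-2-yl)methyl]-7-{[tri(propan-2-yl)silyl]oxy}-4H-chromen-4-one
Product: 26 7-hydroxy-2-{[8-methoxy-4-oxo-2-(propan-2-yl)-4H-chromen-5-yl]methyl}-5-(2-oxopropyl)-4H-chromen-4-one (CNP0592286.0), via phenol ketal 25 (not isolated)
Conditions: Bu4NF, AcOH, THF, 0 °C; then 2 M HCl, THF, rt
Reagents that add atoms: water, O
Why: Fluoride cleaves the aryl silyl ether (buffered with acetic acid so that no free phenoxide meets the pyranones), then aqueous acid hydrolyses the dioxolane. Neither reagent touches the aryl methyl ether.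

## Compound list

1 | 5-bromo-2-methoxyphenol | COc1ccc(Br)cc1O | starting material
2 | 4-bromo-1-methoxy-2-(methoxymethoxy)benzene | COCOc1cc(Br)ccc1OC | intermediate
3 | [6-bromo-3-methoxy-2-(methoxymethoxy)phenyl]lithium | [Li]c1c(Br)ccc(OC)c1OCOC | intermediate
4 | 1-[6-bromo-3-methoxy-2-(methoxymethoxy)phenyl]ethan-1-one | CC(=O)c1c(Br)ccc(OC)c1OCOC | intermediate
5 | 1-[6-bromo-3-methoxy-2-(methoxymethoxy)phenyl]-4-methylpentane-1,3-dione | CC(C)C(=O)CC(=O)c1c(Br)ccc(OC)c1OCOC | intermediate
6 | 5-bromo-8-methoxy-2-(propan-2-yl)-4H-chromen-4-one | COc1ccc(Br)c2c(=O)cc(C(C)C)oc12 | intermediate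
7 | 8-methoxy-2-(propan-2-yl)-5-(4,4,5,5-tetramethyl-1,3,2-dioxaborolan-2-yl)-4H-chromen-4-one | COc1ccc(B2OC(C)(C)C(C)(C)O2)c2c(=O)cc(C(C)C)oc12 | intermediate
8 | kojic acid, 5-hydroxy-2-(hydroxymethyl)-4H-pyran-4-one | OCc1cc(=O)c(O)co1 | starting material
9 | 2-(hydroxymethyl)-5-[(4-methoxyphenyl)methoxy]-4H-pyran-4-one | OCc1cc(=O)c(OCc2ccc(OC)cc2)co1 | intermediate
10 | 2-(chloromethyl)-5-[(4-methoxyphenyl)methoxy]-4H-pyran-4-one | ClCc1cc(=O)c(OCc2ccc(OC)cc2)co1 | intermediate
11 | 8-methoxy-5-({5-[(4-methoxyphenyl)methoxy]-4-oxo-4H-pyran-2-yl}methyl)-2-(propan-2-yl)-4H-chromen-4-one | COc1ccc(Cc2cc(=O)c(OCc3ccc(OC)cc3)co2)c2c(=O)cc(C(C)C)oc12 | intermediate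
12 | 5-[(5-hydroxy-4-oxo-4H-pyran-2-yl)methyl]-8-methoxy-2-(propan-2-yl)-4H-chromen-4-one | COc1ccc(Cc2cc(=O)c(O)co2)c2c(=O)cc(C(C)C)oc12 | intermediate
13 | 6-{[8-methoxy-4-oxo-2-(propan-2-yl)-4H-chromen-5-yl]methyl}-4-oxo-4H-pyran-3-yl trifluoromethanesulfonate | COc1ccc(Cc2cc(=O)c(OS(=O)(=O)C(F)(F)F)co2)c2c(=O)cc(C(C)C)oc12 | intermediate
14 | ethyl (2-methyl-1,3-dioxolan-2-yl)acetate | CCOC(=O)CC1(C)OCCO1 | starting material
15 | (2-methyl-1,3-dioxolan-2-yl)acetaldehyde | O=CCC1(C)OCCO1 | intermediate
16 | 2-methyl-2-(prop-2-yn-1-yl)-1,3-dioxolane | C#CCC1(C)OCCO1 | intermediate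
17 | trimethyl[3-(2-methyl-1,3-dioxolan-2-yl)prop-1-en-2-yl]stannane | C=C(CC1(C)OCCO1)[Sn](C)(C)C | intermediate
18 | 8-methoxy-5-({5-[3-(2-methyl-1,3-dioxolan-2-yl)prop-1-en-2-yl]-4-oxo-4H-pyran-2-yl}methyl)-2-(propan-2-yl)-4H-chromen-4-one | COc1ccc(Cc2cc(=O)c(C(=C)CC3(C)OCCO3)co2)c2c(=O)cc(C(C)C)oc12 | intermediate
19 | acetylene | C#C | starting material
20 | lithium acetylide | [Li]C#C | intermediate
21 | lithium ethynolate | [Li]OC#C | intermediate
22 | (ethynyloxy)tri(propan-2-yl)silane (triisopropylsilyloxyacetylene) | C#CO[Si](C(C)C)(C(C)C)C(C)C | intermediate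
23 | 2-{[8-methoxy-4-oxo-2-(propan-2-yl)-4H-chromen-5-yl]methyl}-5-[(2-methyl-1,3-dioxolan-2-yl)methyl]-7-{[tri(propan-2-yl)silyl]oxy}-6,8a-dihydro-4H-chromen-4-one, racemic at C8a' | COc1ccc(CC2=CC(=O)C3=C(CC4(C)OCCO4)CC(O[Si](C(C)C)(C(C)C)C(C)C)=CC3O2)c2c(=O)cc(C(C)C)oc12 | intermediate
24 | 2-{[8-methoxy-4-oxo-2-(propan-2-yl)-4H-chromen-5-yl]methyl}-5-[(2-methyl-1,3-dioxolan-2-yl)methyl]-7-{[tri(propan-2-yl)silyl]oxy}-4H-chromen-4-one | COc1ccc(Cc2cc(=O)c3c(CC4(C)OCCO4)cc(O[Si](C(C)C)(C(C)C)C(C)C)cc3o2)c2c(=O)cc(C(C)C)oc12 | intermediate
25 | 7-hydroxy-2-{[8-methoxy-4-oxo-2-(propan-2-yl)-4H-chromen-5-yl]methyl}-5-[(2-methyl-1,3-dioxolan-2-yl)methyl]-4H-chromen-4-one | COc1ccc(Cc2cc(=O)c3c(CC4(C)OCCO4)cc(O)cc3o2)c2c(=O)cc(C(C)C)oc12 | intermediate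
26 | 7-hydroxy-2-{[8-methoxy-4-oxo-2-(propan-2-yl)-4H-chromen-5-yl]methyl}-5-(2-oxopropyl)-4H-chromen-4-one (CNP0592286.0) | COc1ccc(Cc2cc(=O)c3c(CC(C)=O)cc(O)cc3o2)c2c(=O)cc(C(C)C)oc12 | target

## Step count and least certain steps

Total: 16 steps. Longest linear sequence: 11 steps (steps 1, 2, 3, 4, 7, 8, 9, 12, 14, 15, 16).

**Step 14 (key step, the one step beyond known chemistry).** Three processes may defeat it:
- The pyranone diene may be too weakly electrophilic, so that no addition occurs.
- The zwitterion may close to a four-membered ring at C4a', or the alkyne may add to the enone of chromone A.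
- The adduct may aromatise in the flask by expelling O1' from C8a', which opens pyranone B irreversibly.

Fallback in known chemistry, from bromide 6 to target 26; ring B is then bought as an arene and pyranone B is closed classically:
- Palladium-catalysed coupling of 6 with BrZnCH2CO2tBu (Pd2(dba)3, XPhos) should give tert-butyl [8-methoxy-4-oxo-2-(propan-2-yl)-4H-chromen-5-yl]acetate F1.
- CF3CO2H frees [8-methoxy-4-oxo-2-(propan-2-yl)-4H-chromen-5-yl]acetic acid F2.
- Carbodiimide esterification with commercial 1-[2,4-bis(benzyloxy)-6-hydroxyphenyl]ethan-1-one gives the aryl ester F3.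
- Baker–Venkataraman rearrangement (KOtBu) gives the 1,3-diketone F4.
- Cyclodehydration (TsOH) gives the 5',7'-bis(benzyloxy)chromone F5.
- BCl3 at −78 °C removes the chelated peri benzyl group and gives the 5'-hydroxy compound F6.
- Tf2O and pyridine give the 5'-triflate F7.
- Palladium-catalysed acetonylation with the tin enolate made from isopropenyl acetate and Bu3SnOMe gives the 7'-benzyl ether of the target F8.
- Hydrogenolysis (H2, Pd/C) returns to 26.

**Step 15.** Elimination of the ring oxygen may outrun hydride abstraction, and the quinone may attack the bridging methylene. Fallback from 23 to 25, replacing hydride abstraction by a syn elimination: PhSeCl selenenylates the silyl enol ether at C8' and gives the α-phenylselanyl ketone F9. Oxidation with H2O2 and pyridine lets the selenoxide eliminate towards C8a'–H, and the dienone tautomerises to phenol 25, which enters the acid stage of step 16.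

**Step 13.** The monoacetylide may disproportionate before it is oxidised, the ynolate may be deprotonated a second time, or silylation may go to carbon. Fallback from 18 to 26 with a different ynol ether of known preparation:
- KOtBu and trichloroethylene give (E)-1-tert-butoxy-1,2-dichloroethene F10.
- nBuLi then methanol give tert-butoxyethyne F11.
- Cycloaddition with 18 as in step 14, kept below room temperature because this ether loses isobutene on heating, gives the tert-butyl dienol ether F12.
- DDQ gives the aryl tert-butyl ether F13.
- Aqueous CF3CO2H removes tert-butyl group and ketal together and returns to 26.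

**Step 7.** Protodeboronation of the peri-substituted boronate and solvolysis of the chloride by the aqueous base may consume both partners. Fallback from 10 and 6 to 11 with reversed polarity: zinc insertion (Zn, LiCl, THF) into 10 gives the pyranylmethylzinc chloride F14, and Negishi coupling with bromide 6 (Pd(OAc)2, SPhos) gives 11. This also makes step 4 unnecessary.

**Step 12.** Slow transmetalation of the 1-substituted stannane may allow cine substitution or reduction of the triflate. Fallback from 16 and 13 to 18 without tin: nickel-catalysed α-hydroalumination of 16 (Ni(dppp)Cl2, iBu2AlH) and trapping with methoxy pinacol borate gives the 2-boryl-1-alkene F15. Suzuki coupling with 13 (Pd(dppf)Cl2, K3PO4, dioxane) gives 18.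

## Further compounds

F1 | step 14 | tert-butyl [8-methoxy-4-oxo-2-(propan-2-yl)-4H-chromen-5-yl]acetate | COc1ccc(CC(=O)OC(C)(C)C)c2c(=O)cc(C(C)C)oc12
F2 | step 14 | [8-methoxy-4-oxo-2-(propan-2-yl)-4H-chromen-5-yl]acetic acid | COc1ccc(CC(=O)O)c2c(=O)cc(C(C)C)oc12
F3 | step 14 | 2-acetyl-3,5-bis(benzyloxy)phenyl [8-methoxy-4-oxo-2-(propan-2-yl)-4H-chromen-5-yl]acetate | COc1ccc(CC(=O)Oc2cc(OCc3ccccc3)cc(OCc3ccccc3)c2C(C)=O)c2c(=O)cc(C(C)C)oc12
F4 | step 14 | 1-[2,4-bis(benzyloxy)-6-hydroxyphenyl]-4-[8-methoxy-4-oxo-2-(propan-2-yl)-4H-chromen-5-yl]butane-1,3-dione | COc1ccc(CC(=O)CC(=O)c2c(O)cc(OCc3ccccc3)cc2OCc2ccccc2)c2c(=O)cc(C(C)C)oc12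
F5 | step 14 | 5,7-bis(benzyloxy)-2-{[8-methoxy-4-oxo-2-(propan-2-yl)-4H-chromen-5-yl]methyl}-4H-chromen-4-one | COc1ccc(Cc2cc(=O)c3c(OCc4ccccc4)cc(OCc4ccccc4)cc3o2)c2c(=O)cc(C(C)C)oc12
F6 | step 14 | 7-(benzyloxy)-5-hydroxy-2-{[8-methoxy-4-oxo-2-(propan-2-yl)-4H-chromen-5-yl]methyl}-4H-chromen-4-one | COc1ccc(Cc2cc(=O)c3c(O)cc(OCc4ccccc4)cc3o2)c2c(=O)cc(C(C)C)oc12
F7 | step 14 | 7-(benzyloxy)-2-{[8-methoxy-4-oxo-2-(propan-2-yl)-4H-chromen-5-yl]methyl}-4-oxo-4H-chromen-5-yl trifluoromethanesulfonate | COc1ccc(Cc2cc(=O)c3c(OS(=O)(=O)C(F)(F)F)cc(OCc4ccccc4)cc3o2)c2c(=O)cc(C(C)C)oc12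
F8 | step 14 | 7-(benzyloxy)-2-{[8-methoxy-4-oxo-2-(propan-2-yl)-4H-chromen-5-yl]methyl}-5-(2-oxopropyl)-4H-chromen-4-one | COc1ccc(Cc2cc(=O)c3c(CC(C)=O)cc(OCc4ccccc4)cc3o2)c2c(=O)cc(C(C)C)oc12
F9 | step 15 | 2-{[8-methoxy-4-oxo-2-(propan-2-yl)-4H-chromen-5-yl]methyl}-5-[(2-methyl-1,3-dioxolan-2-yl)methyl]-8-(phenylselanyl)-8,8a-dihydro-4H-chromene-4,7(6H)-dione | COc1ccc(CC2=CC(=O)C3=C(CC4(C)OCCO4)CC(=O)C([Se]c4ccccc4)C3O2)c2c(=O)cc(C(C)C)oc12
F10 | step 13 | (E)-1-tert-butoxy-1,2-dichloroethene | Cl/C=C(/Cl)OC(C)(C)C
F11 | step 13 | tert-butoxyethyne | C#COC(C)(C)C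
F12 | step 13 | 7-tert-butoxy-2-{[8-methoxy-4-oxo-2-(propan-2-yl)-4H-chromen-5-yl]methyl}-5-[(2-methyl-1,3-dioxolan-2-yl)methyl]-6,8a-dihydro-4H-chromen-4-one, racemic | COc1ccc(CC2=CC(=O)C3=C(CC4(C)OCCO4)CC(OC(C)(C)C)=CC3O2)c2c(=O)cc(C(C)C)oc12
F13 | step 13 | 7-tert-butoxy-2-{[8-methoxy-4-oxo-2-(propan-2-yl)-4H-chromen-5-yl]methyl}-5-[(2-methyl-1,3-dioxolan-2-yl)methyl]-4H-chromen-4-one | COc1ccc(Cc2cc(=O)c3c(CC4(C)OCCO4)cc(OC(C)(C)C)cc3o2)c2c(=O)cc(C(C)C)oc12
F14 | step 7 | chloro({5-[(4-methoxyphenyl)methoxy]-4-oxo-4H-pyran-2-yl}methyl)zinc | Cl[Zn]Cc1cc(=O)c(OCc2ccc(OC)cc2)co1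
F15 | step 12 | 4,4,5,5-tetramethyl-2-[3-(2-methyl-1,3-dioxolan-2-yl)prop-1-en-2-yl]-1,3,2-dioxaborolane | C=C(CC1(C)OCCO1)B1OC(C)(C)C(C)(C)O1
A1 | alternative 1 | 7-hydroxy-2,2-dimethyl-5-[(2-methyl-1,3-dioxolan-2-yl)methyl]-4H-1,3-benzodioxin-4-one | CC1(Cc2cc(O)cc3OC(C)(C)OC(=O)c23)OCCO1
A2 | alternative 1 | 2,2-dimethyl-6-[5-(2-methyl-1,3-dioxolan-2-yl)-2,4-dioxopentyl]-4H-1,3-dioxin-4-one | CC1(CC(=O)CC(=O)CC2=CC(=O)OC(C)(C)O2)OCCO1
A3 | alternative 2 | methyl 2-[8-methoxy-4-oxo-2-(propan-2-yl)-6,7-dihydro-4H-chromen-5-yl]acetate | COC(=O)CC1=C2C(=O)C=C(C(C)C)OC2=C(OC)CC1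
A4 | alternative 2 | methyl 3-[2-(1-methoxyethenyl)-4-oxo-6-(propan-2-yl)-4H-pyran-3-yl]but-3-enoate | COC(=O)CC(=C)c1c(C(=C)OC)oc(C(C)C)cc1=O
A5 | alternative 3 | 7-(benzyloxy)-5-fluoro-2-{[8-methoxy-4-oxo-2-(propan-2-yl)-4H-chromen-5-yl]methyl}-4H-chromen-4-one | COc1ccc(Cc2cc(=O)c3c(F)cc(OCc4ccccc4)cc3o2)c2c(=O)cc(C(C)C)oc12
A6 | alternative 3 | 1-[4-(benzyloxy)-2,6-difluorophenyl]-4-[8-methoxy-4-oxo-2-(propan-2-yl)-4H-chromen-5-yl]butane-1,3-dione | COc1ccc(CC(=O)CC(=O)c2c(F)cc(OCc3ccccc3)cc2F)c2c(=O)cc(C(C)C)oc12
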